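**Proposed synthesis of Magnone B by silicon-tethered radical delivery of the hydroxymethyl carbon**

Atom labels used throughout: ring O1, C2 (bearing Ar = 3,4,5-trimethoxyphenyl), C3 (bearing the hydroxymethyl carbon C6), C4 (bearing C7, which carries Ar′ = 3,4-dimethoxyphenyl), C5 (ring CH2).

Remark on the chemistry: C7 is a stereocentre only in 12, 14, 15 and 16 and is erased in the last step. Its configuration is therefore free, and S (in 12 and 14) is chosen because it is the matched one for the cyclization.

## Analysis of the target

Magnone B (17) is a monocyclic lignan: one oxolane ring (O1, C2, C3, C4, C5) with Ar on C2, a hydroxymethyl group (C6) on C3 and a 3,4-dimethoxybenzoyl group (carbonyl carbon C7) on C4; C5 is an unsubstituted CH2. The three stereocentres are contiguous, (2S,3R,4R) in this numbering: Ar on C2 is trans to C6 on C3, and C6 is cis to C7 on C4. C4 is α to an aryl ketone and can epimerize, and its cis relation to the neighbouring hydroxymethyl group is the more crowded one, so it must be made under kinetic control and cannot be repaired by equilibration. The C2–O1 bond is a benzylic ether of a very electron-rich arene and ionizes under strong acid, both arenes are sensitive to hard oxidants, and the γ-hydroxy ketone can close to a hemiketal. The difficulty is to place three adjacent substituents on a small, flexible ring with one trans and one contra-thermodynamic cis relationship, with no ring fusion in the target to lean on. The route rests on the relationship between the C6 and C7 oxygens across the C3–C4 bond. A C7 carbinol on a C3=C4 dihydrofuran can hold a one-carbon radical on a silicon tether (C7–O–Si–CH2) that reaches C3. The tether carbon becomes C6, and a temporary six-membered ring C3–C4–C7–O–Si–C6 forces C6 and C7 onto the same face.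

## Retrosynthetic reasoning

17 to 16: the C7 carbonyl is traced back to a benzylic carbinol. The ketone is revealed last because C4 becomes epimerizable only once it exists. The forward step must oxidize a secondary benzylic alcohol in the presence of the primary C6 alcohol under neutral conditions.

16 to 15: the C6–OH and C7–OH bonds are traced back to the C6–Si and C7–O–Si bonds of a cyclic siloxane. Oxidative cleavage of a carbon–silicon bond (Tamao–Fleming) touches no stereocentre, so the diol problem becomes the problem of making bicycle 15.

15 to 14: the C3–C6 bond is cut. It is the only carbon–carbon bond at a ring stereocentre that can be made intramolecularly from an oxygen already sitting on C7. Its formation closes the six-membered siloxane ring and sets C3 (bond formation) and C4 (hydrogen transfer) together. The forward reaction has to be 6-endo, attack C3 anti to Ar, and end in a cis ring fusion.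

14 to 12 and 13: the Si–O bond is cut; silylation of the C7 carbinol installs the radical precursor in one step.

12 to 9 and 10 (through 11): the C7–Ar′ bond is cut. Aryl transfer to the enal brings in the second arene late and lets a chiral catalyst choose the C7 configuration. Asymmetric reduction of the corresponding aryl alkenyl ketone was judged less dependable, because both flanking groups are flat sp2 groups of similar size.

9 to 8 to 7: oxidation-level changes only. The ring is closed at the ester level because an acrylate ester is a well-behaved metathesis partner and an α-substituted acrolein is not.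

7 to 6: the C3=C4 bond is cut by ring-closing metathesis. The alkene the radical step needs is exactly the one metathesis delivers, and C2 is not touched.

6 to 4 and 5: the O1–C5 ether bond is cut. Bromide 5 is a symmetric allyl system, so direct and allylic substitution give the same ether.

4 to 3 to 1 and 2: the C2–C3 bond is cut to a vinyl addition, followed by a kinetic resolution. This is the single source of absolute configuration for C2, which then controls C3 and C4.

## Alternatives that were turned down

Alternative 1: The C4–C7 and C2–C3 bonds are cut, and the oxolane is closed afterwards through O1–C2. In the forward key step, lithiated 2-(3,4-dimethoxyphenyl)-1,3-dithiane A2 adds to the β-carbon of (5R)-5-(menthyloxy)furan-2(5H)-one A1 anti to the auxiliary, and the enolate is trapped by aldehyde 1. This gives trans-4-[2-(3,4-dimethoxyphenyl)-1,3-dithian-2-yl]-3-[hydroxy(3,4,5-trimethoxyphenyl)methyl]-5-(menthyloxy)dihydrofuran-2(3H)-one A3.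
- For: two carbon–carbon bonds and both C3 and C4 are set in one flask. The trans relationship on the lactone maps onto the required 3,4-cis relationship once the lactone and acetal carbons are reduced and the ring is re-formed through O1–C2. The sequence is probably about half as long as the chosen one, so it is stronger on step economy and equal on C3/C4 control.
- Against: C2 arises as a carbinol epimer mixture and must be set during an acid-mediated closure through a trimethoxybenzyl cation, so the 2,3-trans outcome rests on substrate bias. The dithiane must then be removed with thiophilic or oxidizing reagents next to two electron-rich arenes, and this frees the epimerizable ketone. A stoichiometric auxiliary is needed.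
- Comparison: the chosen route fixes C2 first in an enantioselective event, never forms a cation at C2, and unveils the ketone in a neutral last step.

Alternative 2: The O1–C2 and C4–C5 bonds are cut, and the ring is built by annulation of a donor–acceptor cyclopropane with formaldehyde A5. The cyclopropane is 1-(3,4-dimethoxybenzoyl)-6-(3,4,5-trimethoxyphenyl)-3-oxabicyclo[3.1.0]hexan-2-one A4. In the key step a Lewis acid activates A4, the oxygen of A5 opens it at the donor carbon with inversion, and the enolate closes onto the oxocarbenium carbon. The product is cis-fused 5-(3,4-dimethoxybenzoyl)-2-(3,4,5-trimethoxyphenyl)-3,7-dioxabicyclo[3.3.0]octan-6-one A6.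
- For: the ring and its oxygen arrive in one convergent step, and the route is short.
- Against: C4 in A6 is quaternary. The extra lactone carbonyl must be removed by decarboxylation, and the C4–H bond is then set by protonation of an enol with nothing to enforce the contra-thermodynamic cis relationship. Inversion at C2 also requires A4 to carry its aryl group cis to the lactone bridge, the more congested isomer. A cyclopropane with this donor and two acceptors can open to a zwitterion and lose its stereochemical information. A5 is a poor, oligomerizing partner.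
- Comparison: shorter on paper, but weakest exactly at the 3,4-cis relationship, which the chosen strategy enforces through a covalent tether.

Alternative 3: The C3–C6 and C4–C7 bonds are cut together. 4-Ethynyl-1,2-dimethoxybenzene A7 and (2S)-2-(3,4,5-trimethoxyphenyl)-2,5-dihydrofuran A8 undergo a gold-catalysed [2+2] cycloaddition to 6-(3,4-dimethoxyphenyl)-2-(3,4,5-trimethoxyphenyl)-3-oxabicyclo[3.2.0]hept-6-ene A9. Ozonolysis of the cyclobutene and selective reduction of the aldehyde would follow.
- For: this is the shortest plan of all and clearly better than the chosen route on step economy. The four-membered ring guarantees the cis relationship, and the aryl group on C2 should direct the alkyne to the opposite face.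
- Against: C3 and C4 of A8 are both secondary and both flanked by an allylic C–O bond, so nothing steers the aryl-bearing alkyne carbon to C4 rather than C3. The wrong regioisomer is a constitutional isomer that cannot be corrected. The alkene is 1,2-disubstituted and inductively deactivated, whereas these cycloadditions favour electron-rich, more substituted alkenes. Ozone must then discriminate against two electron-rich arenes, and the cis keto-aldehyde has two epimerizable centres.
- Comparison: the chosen strategy is longer, but its regiochemistry is decided by construction. The carbinol oxygen sits on C7, which is bonded to C4, so the tether carbon can only reach C3.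

Key step: step 9

## Route

Step 1
Reactants: 1 3,4,5-trimethoxybenzaldehyde; 2 vinylmagnesium bromide
Product: 3 rac-1-(3,4,5-trimethoxyphenyl)prop-2-en-1-ol
Conditions: THF, 0 °C; then aq NH4Cl
Reagents that add atoms: none
Why: Grignard 1,2-addition to an aromatic aldehyde; the carbinol is racemic by design and is resolved in the next step.

Step 2
Reactants: 3 rac-1-(3,4,5-trimethoxyphenyl)prop-2-en-1-ol
Product: 4 (1S)-1-(3,4,5-trimethoxyphenyl)prop-2-en-1-ol
Conditions: Ti(OiPr)4 (0.15 equiv), L-(+)-diisopropyl tartrate (0.2 equiv), t-BuOOH (0.6 equiv), 4 Å MS, CH2Cl2, −20 °C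
Reagents that add atoms: none
Why: Sharpless kinetic resolution; with the L-(+)-tartrate the (R)-carbinol can keep its aryl group away from the ligand on the face of oxygen delivery and is epoxidized, so (S)-4 should remain; running past half conversion trades material for enantiopurity.

Step 3
Reactants: 4 (1S)-1-(3,4,5-trimethoxyphenyl)prop-2-en-1-ol; 5 methyl 2-(bromomethyl)prop-2-enoate
Product: 6 methyl 2-({[(1S)-1-(3,4,5-trimethoxyphenyl)prop-2-en-1-yl]oxy}methyl)prop-2-enoate
Conditions: NaH, THF, 0 °C; then 5, 0 °C to rt
Reagents that add atoms: none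
Why: Williamson etherification; the alkoxide displaces bromide directly or by addition–elimination (SN2′), and both paths give the same ether because the allyl unit of 5 is symmetric; the stereocentre is not involved.

Step 4
Reactants: 6 methyl 2-({[(1S)-1-(3,4,5-trimethoxyphenyl)prop-2-en-1-yl]oxy}methyl)prop-2-enoate
Product: 7 methyl (5S)-5-(3,4,5-trimethoxyphenyl)-2,5-dihydrofuran-3-carboxylate
Conditions: second-generation Grubbs catalyst (H2IMes)(PCy3)Cl2Ru=CHPh (5 mol %), CH2Cl2, 40 °C
Reagents that add atoms: none
Why: Ring-closing metathesis; the carbene loads on the monosubstituted alkene and closes onto the 1,1-disubstituted acrylate to give the five-membered trisubstituted enoate, driven by loss of ethene; C2 is untouched.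

Step 5
Reactants: 7 methyl (5S)-5-(3,4,5-trimethoxyphenyl)-2,5-dihydrofuran-3-carboxylate
Product: 8 [(5S)-5-(3,4,5-trimethoxyphenyl)-2,5-dihydrofuran-3-yl]methanol
Conditions: i-Bu2AlH (2.5 equiv), CH2Cl2, −78 °C; then H2O
Reagents that add atoms: none
Why: 1,2-Reduction of a conjugated ester by an aluminium hydride at low temperature gives the allylic alcohol; the non-basic reagent avoids γ-deprotonation at C2, which would move the double bond and destroy the stereocentre.

Step 6
Reactants: 8 [(5S)-5-(3,4,5-trimethoxyphenyl)-2,5-dihydrofuran-3-yl]methanol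
Product: 9 (5S)-5-(3,4,5-trimethoxyphenyl)-2,5-dihydrofuran-3-carbaldehyde
Conditions: Dess–Martin periodinane, pyridine, CH2Cl2, 0 °C to rt
Reagents that add atoms: none
Why: Dess–Martin oxidation stops cleanly at the enal; the weakly buffered, metal-free conditions avoid both dehydrogenation of the dihydrofuran to a furan and base-induced migration of the double bond.

Step 7
Reactants: 9 (5S)-5-(3,4,5-trimethoxyphenyl)-2,5-dihydrofuran-3-carbaldehyde; 10 (3,4-dimethoxyphenyl)boronic acid
Product: 12 (S)-(3,4-dimethoxyphenyl)[(5S)-5-(3,4,5-trimethoxyphenyl)-2,5-dihydrofuran-3-yl]methanol, via (3,4-dimethoxyphenyl)(ethyl)zinc 11 (not isolated)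
Conditions: 10, Et2Zn (3 equiv), toluene, 60 °C; then (−)-MIB (10 mol %), 9, 0 °C; then H2O
Reagents that add atoms: none
Why: Catalytic enantioselective aryl transfer to an α-branched enal from a mixed arylethylzinc made by boron–zinc exchange; aryl migrates much faster than ethyl, and the zinc complex of (−)-MIB ((2S)-3-exo-morpholinoisoborneol) is expected to deliver it to the Si face of the formyl group as in its dialkylzinc additions, which sets C7 as S; the remote C2 centre should have little influence.

Step 8
Reactants: 12 (S)-(3,4-dimethoxyphenyl)[(5S)-5-(3,4,5-trimethoxyphenyl)-2,5-dihydrofuran-3-yl]methanol; 13 (bromomethyl)chlorodimethylsilane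
Product: 14 (bromomethyl){(S)-(3,4-dimethoxyphenyl)[(5S)-5-(3,4,5-trimethoxyphenyl)-2,5-dihydrofuran-3-yl]methoxy}dimethylsilane
Conditions: Et3N, DMAP (cat.), CH2Cl2, 0 °C
Reagents that add atoms: none
Why: O-Silylation of a secondary alcohol with a chlorosilane and amine base; the Si–Cl bond reacts far faster than the C–Br bond, and the labile silyl ether is filtered and used without chromatography.

Step 9
Reactants: 14 (bromomethyl){(S)-(3,4-dimethoxyphenyl)[(5S)-5-(3,4,5-trimethoxyphenyl)-2,5-dihydrofuran-3-yl]methoxy}dimethylsilane
Product: 15 (1R,2R,6S,7S)-2-(3,4-dimethoxyphenyl)-4,4-dimethyl-7-(3,4,5-trimethoxyphenyl)-3,8-dioxa-4-silabicyclo[4.3.0]nonane (cis-fused)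
Conditions: Bu3SnH (1.3 equiv, syringe pump), AIBN (0.1 equiv), benzene (0.01 M), 80 °C
Reagents that add atoms: none
Why: The tributyltin radical abstracts bromine from 14 to give an α-silylmethyl radical, which adds to C3 of the ring alkene; the resulting tertiary C4 radical takes a hydrogen atom from Bu3SnH and carries the chain. The closest known reaction type is the radical cyclization of (bromomethyl)dimethylsilyl ethers of allylic alcohols in its 6-endo variant, seen when the internal alkene carbon is fully substituted. One ring is closed, the six-membered siloxane C3–C4–C7–O–Si–C6, by 6-endo-trig attack; 5-exo attack would have to build a quaternary spiro centre at C4 and a tighter ring around the long Si–C and Si–O bonds, so attack at the less substituted C3 should win. C3 is set by the face of attack: the tether can swing to either face, and the choice is made by the C2 aryl group, which shields its own face, reinforced by C7, whose S configuration puts Ar′ pseudo-equatorial in the chair-like transition state for attack on the open face. C4 is set in the hydrogen transfer: the new siloxane ring covers the face that carries C6, and a trans-fused bicyclo[4.3.0] system would be strained, so hydrogen should arrive from the opposite face and leave C6 and C7 cis. The step needs 6-endo regioselectivity, facial selectivity at C3 and at C4, and cyclization faster than direct reduction of the first radical. These are secured, in that order, by the substitution pattern of the alkene, by the C2 and C7 substituents, by the ring fusion, and by keeping the stannane concentration low.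

Step 10
Reactants: 15 (1R,2R,6S,7S)-2-(3,4-dimethoxyphenyl)-4,4-dimethyl-7-(3,4,5-trimethoxyphenyl)-3,8-dioxa-4-silabicyclo[4.3.0]nonane
Product: 16 (R)-(3,4-dimethoxyphenyl)[(3R,4R,5S)-4-(hydroxymethyl)-5-(3,4,5-trimethoxyphenyl)oxolan-3-yl]methanol
Conditions: H2O2 (30 % aq), KF, KHCO3, THF/MeOH, rt to 50 °C
Reagents that add atoms: hydrogen peroxide, OO
Why: Tamao–Fleming oxidation; fluoride and bicarbonate activate the alkoxysilane, the C6–Si bond migrates to peroxide oxygen to give C6–OH, and the Si–O–C7 bond is hydrolysed; no stereocentre is touched and the aryl ethers are inert to basic peroxide.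

Step 11
Reactants: 16 (R)-(3,4-dimethoxyphenyl)[(3R,4R,5S)-4-(hydroxymethyl)-5-(3,4,5-trimethoxyphenyl)oxolan-3-yl]methanol
Product: 17 Magnone B, (3,4-dimethoxyphenyl)[(3R,4R,5S)-4-(hydroxymethyl)-5-(3,4,5-trimethoxyphenyl)oxolan-3-yl]methanone
Conditions: activated MnO2, CH2Cl2, rt
Reagents that add atoms: none
Why: Selective oxidation of a benzylic alcohol on the MnO2 surface, which is much faster than oxidation of the unactivated primary alcohol; the neutral heterogeneous medium should not enolize the new ketone, so the 3,4-cis arrangement is kept.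

## Compound list

1 | 3,4,5-trimethoxybenzaldehyde | COc1cc(C=O)cc(OC)c1OC | starting material
2 | vinylmagnesium bromide | C=C[Mg]Br | starting material
3 | rac-1-(3,4,5-trimethoxyphenyl)prop-2-en-1-ol | C=CC(O)c1cc(OC)c(OC)c(OC)c1 | intermediate
4 | (1S)-1-(3,4,5-trimethoxyphenyl)prop-2-en-1-ol | C=C[C@H](O)c1cc(OC)c(OC)c(OC)c1 | intermediate
5 | methyl 2-(bromomethyl)prop-2-enoate | C=C(CBr)C(=O)OC | starting material
6 | methyl 2-({[(1S)-1-(3,4,5-trimethoxyphenyl)prop-2-en-1-yl]oxy}methyl)prop-2-enoate | C=C[C@H](OCC(=C)C(=O)OC)c1cc(OC)c(OC)c(OC)c1 | intermediate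
7 | methyl (5S)-5-(3,4,5-trimethoxyphenyl)-2,5-dihydrofuran-3-carboxylate | COC(=O)C1=C[C@@H](c2cc(OC)c(OC)c(OC)c2)OC1 | intermediate
8 | [(5S)-5-(3,4,5-trimethoxyphenyl)-2,5-dihydrofuran-3-yl]methanol | OCC1=C[C@@H](c2cc(OC)c(OC)c(OC)c2)OC1 | intermediate
9 | (5S)-5-(3,4,5-trimethoxyphenyl)-2,5-dihydrofuran-3-carbaldehyde | O=CC1=C[C@@H](c2cc(OC)c(OC)c(OC)c2)OC1 | intermediate
10 | (3,4-dimethoxyphenyl)boronic acid | COc1ccc(B(O)O)cc1OC | starting material
11 | (3,4-dimethoxyphenyl)(ethyl)zinc | CC[Zn]c1ccc(OC)c(OC)c1 | intermediate (not isolated)
12 | (S)-(3,4-dimethoxyphenyl)[(5S)-5-(3,4,5-trimethoxyphenyl)-2,5-dihydrofuran-3-yl]methanol | O[C@@H](c1ccc(OC)c(OC)c1)C1=C[C@@H](c2cc(OC)c(OC)c(OC)c2)OC1 | intermediate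
13 | (bromomethyl)chlorodimethylsilane | C[Si](C)(Cl)CBr | starting material
14 | (bromomethyl){(S)-(3,4-dimethoxyphenyl)[(5S)-5-(3,4,5-trimethoxyphenyl)-2,5-dihydrofuran-3-yl]methoxy}dimethylsilane | BrC[Si](C)(C)O[C@@H](c1ccc(OC)c(OC)c1)C1=C[C@@H](c2cc(OC)c(OC)c(OC)c2)OC1 | intermediate
15 | (1R,2R,6S,7S)-2-(3,4-dimethoxyphenyl)-4,4-dimethyl-7-(3,4,5-trimethoxyphenyl)-3,8-dioxa-4-silabicyclo[4.3.0]nonane, cis-fused | C[Si]1(C)O[C@@H](c2ccc(OC)c(OC)c2)[C@H]3CO[C@H](c4cc(OC)c(OC)c(OC)c4)[C@H]3C1 | intermediate
16 | (R)-(3,4-dimethoxyphenyl)[(3R,4R,5S)-4-(hydroxymethyl)-5-(3,4,5-trimethoxyphenyl)oxolan-3-yl]methanol | O[C@@H](c1ccc(OC)c(OC)c1)[C@H]1CO[C@H](c2cc(OC)c(OC)c(OC)c2)[C@H]1CO | intermediate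
17 | Magnone B, (3,4-dimethoxyphenyl)[(3R,4R,5S)-4-(hydroxymethyl)-5-(3,4,5-trimethoxyphenyl)oxolan-3-yl]methanone | COc1ccc(C(=O)[C@H]2CO[C@H](c3cc(OC)c(OC)c(OC)c3)[C@H]2CO)cc1OC | target

## Step count and least certain steps

Total step count: 11. Longest linear sequence: 11 steps (1 to 17); 2, 5, 10 and 13 are purchased.

**Step 9 (key step).** Three things can go wrong.
- The first radical may be reduced before it cyclizes, because addition to a trisubstituted alkene is slow.
- Closure may go 5-exo at C4.
- Facial control may be poor, either at C3 or in the hydrogen transfer at C4, which would give a trans ring fusion.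

Fallback, from 7 back to 17: copper-mediated conjugate addition of 2 (CuI, Me3SiCl, THF, −78 °C) should place a vinyl group on C3 anti to the aryl group. This gives methyl (4S,5S)-4-ethenyl-5-(3,4,5-trimethoxyphenyl)oxolane-3-carboxylate F1 as both epimers at the ester carbon. Ozonolysis with NaBH4 work-up gives methyl (4R,5S)-4-(hydroxymethyl)-5-(3,4,5-trimethoxyphenyl)oxolane-3-carboxylate F2. DBU should funnel both epimers into (1R,5R,6S)-6-(3,4,5-trimethoxyphenyl)-3,7-dioxabicyclo[3.3.0]octan-2-one F3, because only the cis isomer can lactonize. One equivalent of commercial 3,4-dimethoxyphenylmagnesium bromide at −78 °C then opens the lactone to 17.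

**Step 7.** Facial selectivity of the aryl transfer may be poor, ethyl may transfer in competition, or an uncatalysed background addition may be promoted by the many Lewis-basic oxygens.

Fallback, from 9 back to 12: addition of 3,4-dimethoxyphenylmagnesium bromide (THF, −78 °C) should give 12 together with its C7 epimer, (R)-(3,4-dimethoxyphenyl)[(5S)-5-(3,4,5-trimethoxyphenyl)-2,5-dihydrofuran-3-yl]methanol F4, which is separated by chromatography. F4 is oxidized with Dess–Martin periodinane to (3,4-dimethoxyphenyl)[(5S)-5-(3,4,5-trimethoxyphenyl)-2,5-dihydrofuran-3-yl]methanone F5. Reduction of F5 with NaBH4/CeCl3 returns the epimer pair for another separation. Since C7 is erased in step 11, F4 could also be taken through steps 8 to 11, relying on the C2 aryl group alone.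

**Step 2.** The monosubstituted alkene is epoxidized slowly, so the two enantiomers may be discriminated incompletely. The Lewis-acidic titanium alkoxide may also ionize the electron-rich carbinol.

Fallback, from 3 back to 4: lipase-catalysed acylation (Burkholderia cepacia lipase, vinyl acetate, t-BuOMe, rt) should acetylate the R enantiomer to (1R)-1-(3,4,5-trimethoxyphenyl)prop-2-en-1-yl acetate F6 and leave 4, which is separated by chromatography.

**Step 11.** The oxidation may be sluggish, the C4 centre may be lost by enolization on a basic batch of oxidant, or the primary alcohol may be oxidized and lead to a lactol.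

Fallback, from 16 back to 17: the primary alcohol is silylated selectively (t-BuMe2SiCl, imidazole) to (R)-[(3R,4R,5S)-4-({[tert-butyl(dimethyl)silyl]oxy}methyl)-5-(3,4,5-trimethoxyphenyl)oxolan-3-yl](3,4-dimethoxyphenyl)methanol F7. Dess–Martin oxidation gives (3,4-dimethoxyphenyl)[(3R,4R,5S)-4-({[tert-butyl(dimethyl)silyl]oxy}methyl)-5-(3,4,5-trimethoxyphenyl)oxolan-3-yl]methanone F8. Buffered HF·pyridine then frees 17.

## Further compounds

F1 | step 9 | methyl (4S,5S)-4-ethenyl-5-(3,4,5-trimethoxyphenyl)oxolane-3-carboxylate (both epimers at C3) | COC(=O)C1CO[C@H](c2cc(OC)c(OC)c(OC)c2)[C@H]1C=C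
F2 | step 9 | methyl (4R,5S)-4-(hydroxymethyl)-5-(3,4,5-trimethoxyphenyl)oxolane-3-carboxylate (both epimers at C3) | COC(=O)C1CO[C@H](c2cc(OC)c(OC)c(OC)c2)[C@H]1CO
F3 | step 9 | (1R,5R,6S)-6-(3,4,5-trimethoxyphenyl)-3,7-dioxabicyclo[3.3.0]octan-2-one | O=C1[C@H]2CO[C@H](c3cc(OC)c(OC)c(OC)c3)[C@H]2CO1
F4 | step 7 | (R)-(3,4-dimethoxyphenyl)[(5S)-5-(3,4,5-trimethoxyphenyl)-2,5-dihydrofuran-3-yl]methanol | O[C@H](c1ccc(OC)c(OC)c1)C1=C[C@@H](c2cc(OC)c(OC)c(OC)c2)OC1
F5 | step 7 | (3,4-dimethoxyphenyl)[(5S)-5-(3,4,5-trimethoxyphenyl)-2,5-dihydrofuran-3-yl]methanone | O=C(c1ccc(OC)c(OC)c1)C1=C[C@@H](c2cc(OC)c(OC)c(OC)c2)OC1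
F6 | step 2 | (1R)-1-(3,4,5-trimethoxyphenyl)prop-2-en-1-yl acetate | C=C[C@@H](OC(C)=O)c1cc(OC)c(OC)c(OC)c1
F7 | step 11 | (R)-[(3R,4R,5S)-4-({[tert-butyl(dimethyl)silyl]oxy}methyl)-5-(3,4,5-trimethoxyphenyl)oxolan-3-yl](3,4-dimethoxyphenyl)methanol | O[C@@H](c1ccc(OC)c(OC)c1)[C@H]1CO[C@H](c2cc(OC)c(OC)c(OC)c2)[C@H]1CO[Si](C)(C)C(C)(C)C
F8 | step 11 | (3,4-dimethoxyphenyl)[(3R,4R,5S)-4-({[tert-butyl(dimethyl)silyl]oxy}methyl)-5-(3,4,5-trimethoxyphenyl)oxolan-3-yl]methanone | COc1ccc(C(=O)[C@H]2CO[C@H](c3cc(OC)c(OC)c(OC)c3)[C@H]2CO[Si](C)(C)C(C)(C)C)cc1OC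
A1 | alternative 1 | (5R)-5-{[(1R,2S,5R)-5-methyl-2-(propan-2-yl)cyclohexyl]oxy}furan-2(5H)-one | O=C1C=C[C@H](O[C@@H]2C[C@H](C)CC[C@H]2C(C)C)O1
A2 | alternative 1 | 2-(3,4-dimethoxyphenyl)-1,3-dithiane | COc1ccc(C2SCCCS2)cc1OC
A3 | alternative 1 | trans-4-[2-(3,4-dimethoxyphenyl)-1,3-dithian-2-yl]-3-[hydroxy(3,4,5-trimethoxyphenyl)methyl]-5-(menthyloxy)dihydrofuran-2(3H)-one (carbinol epimers) | O=C1O[C@@H](O[C@@H]2C[C@H](C)CC[C@H]2C(C)C)[C@H](C3(c4ccc(OC)c(OC)c4)SCCCS3)[C@H]1C(O)c5cc(OC)c(OC)c(OC)c5
A4 | alternative 2 | 1-(3,4-dimethoxybenzoyl)-6-(3,4,5-trimethoxyphenyl)-3-oxabicyclo[3.1.0]hexan-2-one, aryl group cis to the lactone bridge | O=C(c1ccc(OC)c(OC)c1)[C@]12[C@@H](c3cc(OC)c(OC)c(OC)c3)[C@H]1COC2=O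
A5 | alternative 2 | formaldehyde | C=O
A6 | alternative 2 | cis-fused 5-(3,4-dimethoxybenzoyl)-2-(3,4,5-trimethoxyphenyl)-3,7-dioxabicyclo[3.3.0]octan-6-one | O=C(c1ccc(OC)c(OC)c1)[C@]23CO[C@H](c4cc(OC)c(OC)c(OC)c4)[C@H]2COC3=O
A7 | alternative 3 | 4-ethynyl-1,2-dimethoxybenzene | C#Cc1ccc(OC)c(OC)c1
A8 | alternative 3 | (2S)-2-(3,4,5-trimethoxyphenyl)-2,5-dihydrofuran | C1=C[C@@H](c2cc(OC)c(OC)c(OC)c2)OC1
A9 | alternative 3 | 6-(3,4-dimethoxyphenyl)-2-(3,4,5-trimethoxyphenyl)-3-oxabicyclo[3.2.0]hept-6-ene | C1(c2ccc(OC)c(OC)c2)=C[C@@H]3[C@@H](c4cc(OC)c(OC)c(OC)c4)OC[C@H]13
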